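**The choice.** You must decide whether the epsilon flask deserves more gas, and a sparing charge wants that answer from the runs in hand.

| flask | substrate | gas phase | protic impurity | remark | time |
|---|---|---|---|---|---|
| epsilon | 27 mM | 2.5 mM (held) | 8.1 mM | the very flask that is asked about, followed so far |  |
| theta | 40 mM | 2.5 mM (held) | 8.1 mM | run made earlier |  |
| flask | 27 mM | 2.5 mM (held) | 8.10 mM |  | 6.0 d |

| run | time / d | target / % | substrate / % |
|---|---|---|---|
| epsilon | 0.625 | 23.4 | 58.7 |
| epsilon | 1.25 | 41.0 | 17.2 |
| epsilon | 1.67 | 47.0 | 4.8 |
| epsilon | 2.50 | 49.8 | 0.1 |
| theta | 0.208 | 6.5 | 90.3 |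
| theta | 0.417 | 11.8 | 78.3 |
| theta | 1.04 | 23.6 | 36.2 |
| theta | 2.50 | 37.3 | 0.2 |

(each reading ± 0.3 percentage points)

- at the start none of the gas phase is in solution

1. amount of target at 6.0 d, in percent of the substrate charged
2. concentration of dissolved gas in solution at 3.0 d, in percent of saturation
3. the change that raises the amount of target at 6.0 d, in percent of the substrate charged most ("none" if none brings more than 2 percentage points) (noon / autumn / none)
4. amount of target at 6.0 d, in percent of the substrate charged, after autumn

- noon: doubling the saturation concentration of gas phase, all else as stated
- autumn: doubling the transfer coefficient of the gas phase, all else as stated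

**Count turnovers.** Let L be the substrate lost and P the target standing. I suppose each lost substrate either makes a target or meets and destroys one. Then the target made is M = (L + P) divided by 2, and the target destroyed is D = (L − P) divided by 2. At 2.50 d the epsilon run has P = 13.4 mM and L = 27.0 mM, so M = 20.2 mM and D = 6.76 mM.

**Balance target.** Call G the target level at which making and destroying run equal; I take it to grow with dissolved gas. Then D/M is the mean target over G. Taking that mean as half of P gives G = 20.1 mM. The theta run gives 16.4 mM at the same saturation.

**My bracket.** For y, the remaining substrate can still make target or destroy it. So the floor is 49.7% and the roof 49.9%. For autumn, I take 49.8% as the floor, supposing that faster transfer does not lower G. The roof is G doubled, as I reckon for noon: P = 17.4 mM, or 64.4%. By hand I get no closer than the midpoint, 57.1%. I choose noon, worth 15 percentage points. The readings show no dissolved gas, so I give no figure for sat.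

**The result.** The forecast gave 50%, 53%, none and, below my autumn bracket, 43%, holding that “More gas only speeds the side loss”. The flask gives 49.8%, 82.2% and 57.3%, and the best change is noon: it adds 14 points, autumn 7.4 points.

    gas phase ⇌ dissolved gas, rate k1*(csat - [dissolved gas]) (kL = 0.00869 min⁻¹)
    substrate + dissolved gas → target (k = 0.939 M⁻¹ min⁻¹)
    substrate + target → side product (k = 0.0427 M⁻¹ min⁻¹)
    dissolved gas + protic impurity → quenched reagent (k = 3.44 M⁻¹ min⁻¹)
    2 dissolved gas → homo dimer (k = 0.455 M⁻¹ min⁻¹)

**At rest.** Doubled G promised 15 points, and noon shows 14 points. With G held, I reckon 77.0% for the neighbour charged with 6.8 mM of substrate, and it gives 83.1%. This flask has 0% of its substrate, the limiting reagent, left at 6.00 d. At 60.0 d its target still reads 49.8% and its side product 50.2%. Dissolved gas holds at 2.06 mM, but homo dimer climbs from 13.1 mM to 163 mM, a further 150 mM.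

The numbers in the tables stem from a simulated flask with made-up constants; the scatter is artificial.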